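**Plan** (longipinane numbering: C1 ring carbonyl, C2=C3 with C15 on C3, bridgeheads C4 and C11, cyclobutane carbons C5 (CH) and C10 (bears C14), C6 = CMe2, C7–C9 oxygenated)
1. Retrosynthesis: remove the two acyl groups, then the C7/C8 diol (from C7=C8), then C5–H (from C5–OH), then cut C5–C6 (vinylogous aldol).
2. The remaining bicyclo[3.1.1]heptanone is cut at C5–C11 and C4–C10 together (intramolecular vinylketene–alkene [2+2]); the acyclic acid is cut at C1–C2 (vinylogous Mukaiyama aldol).
3. Enabling feature: C5 of the cyclobutane carries only H and C6, both installable later, so it can be the ketene carbonyl carbon. C10 is fully substituted (C14, C9), so C11=C10 is a polarised trisubstituted alkene that forces the crossed mode. C3 carries a methyl, so a 3-methylalk-2-enoyl chloride gives the vinylketene, and C1 is carried as a silyl ether.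
4. Forward: acyclic chain → four- and six-membered rings in one step → seven-membered ring by C6→C5 aldol → C5 deoxygenation → enone → diol → esters.
5. Stereochemistry: a catalyst-set silyloxy centre at C1 steers the cage centres C4, C10 and C11 (A(1,3) strain; E-alkene geometry) and is erased on oxidation. C5–H is fixed by the ring, C9 by oxazaborolidine reduction, and C8/C7 by syn-osmylation anti to the C9 ester.
6. Isomer mixtures that converge: 2E/2Z acyl chlorides (one vinylketene), carbinol epimers 18 (one enone), dienolate isomers (one aldol).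

Key step: step 8

Assumption: in the oxazaborolidine reduction (step 15) the quaternary carbon acts as the large group and the cis-alkene as the small one; if the sense proves opposite, the (R)-catalyst is used.

Step 1
Reactants: 1 1-(tert-butyldimethylsilyloxy)propan-2-one; 2 triethyl phosphonoacetate
Product: 3 ethyl (E)-4-(tert-butyldimethylsilyloxy)-3-methylbut-2-enoate
Conditions: NaH, THF, 0 °C to rt; minor Z isomer removed by chromatography
Reagents that add atoms: none
Why: Horner–Wadsworth–Emmons olefination of an α-silyloxy methyl ketone, which should favour the E-enoate because the larger CH2OTBS group avoids the ester.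

Step 2
Reactants: 3 ethyl (E)-4-(tert-butyldimethylsilyloxy)-3-methylbut-2-enoate
Product: 4 (E)-4-(tert-butyldimethylsilyloxy)-3-methylbut-2-en-1-ol
Conditions: i-Bu2AlH (2.2 equiv), CH2Cl2, −78 °C; Rochelle-salt work-up
Reagents that add atoms: none
Why: 1,2-reduction of the enoate by the aluminium hydride should give the allylic alcohol without touching the silyl ether or the alkene geometry.

Step 3
Reactants: 4 (E)-4-(tert-butyldimethylsilyloxy)-3-methylbut-2-en-1-ol
Product: 5 (E)-4-(tert-butyldimethylsilyloxy)-3-methylbut-2-enal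
Conditions: MnO2, CH2Cl2, rt
Reagents that add atoms: none
Why: MnO2 oxidises allylic alcohols selectively to enals under neutral conditions that should not isomerise the E-alkene.

Step 4
Reactants: 6 ethyl 3-methylbut-2-enoate
Product: 8 tert-butyl[(1-ethoxy-3-methylbuta-1,3-dien-1-yl)oxy]dimethylsilane, via lithium dienolate 7 (not isolated)
Conditions: LiN(i-Pr)2, THF, −78 °C; then TBSCl, DMPU, −78 °C to rt
Reagents that add atoms: tert-butyldimethylsilyl chloride, CC(C)(C)[Si](C)(C)Cl
Why: γ-deprotonation of the senecioate and O-silylation of the extended enolate should give the silyl dienol ether needed as the vinylogous donor.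

Step 5
Reactants: 5 (E)-4-(tert-butyldimethylsilyloxy)-3-methylbut-2-enal; 8 tert-butyl[(1-ethoxy-3-methylbuta-1,3-dien-1-yl)oxy]dimethylsilane
Product: 9 ethyl (2E,5S,6E)-8-(tert-butyldimethylsilyloxy)-5-hydroxy-3,7-dimethylocta-2,6-dienoate
Conditions: SiCl4, (S,S)-bisphosphoramide catalyst [two (S)-N,N′-dimethyl-1,1′-binaphthyl-2,2′-diamine-derived cyclic phosphoramide units, P(=O)–N(CH3)–, joined by a pentane-1,5-diyl chain] (5 mol %), i-Pr2NEt (cat.), CH2Cl2, −78 °C; aq. NaHCO3
Reagents that add atoms: none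
Why: Lewis-base-activated SiCl4 vinylogous Mukaiyama aldol addition, in which the chiral trichlorosilyl cation binds the enal and the dienol ether should attack through its γ-carbon on the Si face to set the (5S) carbinol (the (R,R)-catalyst would give the enantiomer).

Step 6
Reactants: 9 ethyl (2E,5S,6E)-8-(tert-butyldimethylsilyloxy)-5-hydroxy-3,7-dimethylocta-2,6-dienoate
Product: 10 ethyl (2E,5S,6E)-8-(tert-butyldimethylsilyloxy)-5-(tert-butyldiphenylsilyloxy)-3,7-dimethylocta-2,6-dienoate
Conditions: TBDPSCl, imidazole, DMF, rt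
Reagents that add atoms: tert-butyldiphenylsilyl chloride, CC(C)(C)[Si](Cl)(c1ccccc1)c1ccccc1
Why: Silylation of the secondary allylic alcohol gives a bulky, robust ether that can later be kept while the primary TBS ether is removed.

Step 7
Reactants: 10 ethyl (2E,5S,6E)-8-(tert-butyldimethylsilyloxy)-5-(tert-butyldiphenylsilyloxy)-3,7-dimethylocta-2,6-dienoate
Product: 11 (2E,5S,6E)-8-(tert-butyldimethylsilyloxy)-5-(tert-butyldiphenylsilyloxy)-3,7-dimethylocta-2,6-dienoic acid
Conditions: LiOH, THF/MeOH/H2O, 40 °C; then dilute HCl to pH 4 at 0 °C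
Reagents that add atoms: lithium hydroxide (hydroxide oxygen), [Li+].[OH-]
Why: Saponification of the β-methyl enoate should leave both silyl ethers intact and give the acid for ketene generation.

Step 8
Reactants: 11 (2E,5S,6E)-8-(tert-butyldimethylsilyloxy)-5-(tert-butyldiphenylsilyloxy)-3,7-dimethylocta-2,6-dienoic acid
Product: 14 (1R,4S,5R,7R)-4-(tert-butyldiphenylsilyloxy)-7-[(tert-butyldimethylsilyloxy)methyl]-7-methyl-2-methylidenebicyclo[3.1.1]heptan-6-one, via acid chloride 12 (not isolated), via vinylketene 13 (not isolated)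
Conditions: 1-chloro-N,N,2-trimethylprop-1-en-1-amine, CH2Cl2, 0 °C to rt; then slow addition to Et3N, toluene, 110 °C, high dilution
Reagents that add atoms: none
Why: 1,4-Dehydrochlorination of 12 by Et3N gives vinylketene 13 (2E and 2Z acyl chlorides funnel into it), which undergoes a thermal, concerted but asynchronous [π2s+π2a] ketene–alkene cycloaddition in which the electrophilic ketene carbon bonds to the less substituted alkene carbon and the ketene terminus to the methyl-bearing carbon. The closest known reaction type is the intramolecular [2+2] cycloaddition of vinylketenes generated from 3-methylalka-2,6-dienoyl chlorides to give 2-methylidenebicyclo[3.1.1]heptan-6-ones. The six-membered ring closes 6-exo at the alkene (endo to the ketene C=C) and the four-membered ring by crossed collapse of the incipient tertiary cation centre onto the ketene terminus. The bridgeheads C1 and C5 can only be cis-bridged, C7 follows from suprafacial addition to the E-alkene (methyl syn to the methylidene bridge, CH2OTBS over the carbonyl), and the absolute sense comes from the 4-silyloxy centre, whose C–H eclipses the alkene to avoid A(1,3) strain with the cis methyl so that the ketene adds anti to OTBDPS. The step needs crossed rather than fused regiochemistry (secured by the polarised trisubstituted alkene on a three-atom tether), facial selectivity (secured by the allylic stereocentre) and cyclisation over ketene dimerisation (secured by slow addition at high dilution).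

Step 9
Reactants: 14 (1R,4S,5R,7R)-4-(tert-butyldiphenylsilyloxy)-7-[(tert-butyldimethylsilyloxy)methyl]-7-methyl-2-methylidenebicyclo[3.1.1]heptan-6-one
Product: 15 (1R,4S,5R,7R)-4-(tert-butyldiphenylsilyloxy)-7-(hydroxymethyl)-7-methyl-2-methylidenebicyclo[3.1.1]heptan-6-one
Conditions: HF·pyridine, pyridine, THF, 0 °C
Reagents that add atoms: none
Why: Buffered HF should cleave the primary TBS ether much faster than the secondary TBDPS ether and does not affect the non-enolisable cyclobutanone.

Step 10
Reactants: 15 (1R,4S,5R,7R)-4-(tert-butyldiphenylsilyloxy)-7-(hydroxymethyl)-7-methyl-2-methylidenebicyclo[3.1.1]heptan-6-one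
Product: 16 (1R,4S,5R,7R)-4-(tert-butyldiphenylsilyloxy)-7-methyl-2-methylidene-6-oxobicyclo[3.1.1]heptane-7-carbaldehyde
Conditions: Dess–Martin periodinane, NaHCO3, CH2Cl2, rt
Reagents that add atoms: none
Why: Dess–Martin oxidation under buffered conditions should give the α-quaternary, non-enolisable aldehyde.

Step 11
Reactants: 16 (1R,4S,5R,7R)-4-(tert-butyldiphenylsilyloxy)-7-methyl-2-methylidene-6-oxobicyclo[3.1.1]heptane-7-carbaldehyde; 17 3-methylbut-1-yne
Product: 18 (1R,4S,5R,7R)-4-(tert-butyldiphenylsilyloxy)-7-[(E)-1-hydroxy-4-methylpent-2-enyl]-7-methyl-2-methylidenebicyclo[3.1.1]heptan-6-one (both carbinol epimers)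
Conditions: 17, Cp2Zr(H)Cl, CH2Cl2, rt; Me2Zn, −65 °C; then 16, 0 °C; aq. NH4Cl
Reagents that add atoms: none
Why: Syn hydrozirconation gives the E-alkenylzirconocene and Zr-to-Zn exchange an alkenylzinc that should add to the aldehyde much faster than to the hindered cyclobutanone; the new carbinol centre forms unselectively and is erased in step 12.

Step 12
Reactants: 18 (1R,4S,5R,7R)-4-(tert-butyldiphenylsilyloxy)-7-[(E)-1-hydroxy-4-methylpent-2-enyl]-7-methyl-2-methylidenebicyclo[3.1.1]heptan-6-one
Product: 19 (1R,4S,5R,7R)-4-(tert-butyldiphenylsilyloxy)-7-methyl-7-[(E)-4-methylpent-2-enoyl]-2-methylidenebicyclo[3.1.1]heptan-6-one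
Conditions: Dess–Martin periodinane, NaHCO3, CH2Cl2, rt
Reagents that add atoms: none
Why: Dess–Martin oxidation of the allylic alcohol converts both epimers into the single enone that holds the γ-CH needed for ring closure.

Step 13
Reactants: 19 (1R,4S,5R,7R)-4-(tert-butyldiphenylsilyloxy)-7-methyl-7-[(E)-4-methylpent-2-enoyl]-2-methylidenebicyclo[3.1.1]heptan-6-one
Product: 21 1-(tert-butyldiphenylsilyloxy)-5-hydroxylongipina-3(15),7-dien-9-one, via potassium dienolate 20 (not isolated)
Conditions: KOt-Bu (0.3 equiv), t-BuOH/THF, 0 °C to rt; AcOH quench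
Reagents that add atoms: none
Why: Intramolecular vinylogous aldol addition under equilibrating conditions, in which the γ-CH is the only acidic position (no α′-H, cyclobutanone flanked by bridgeheads), dienolate geometries and any strained α-adduct equilibrate, and only γ-attack can bridge C10 to C5 through a seven-membered ring, helped by relief of cyclobutanone angle strain; the tether delivers C6 to the lower face so the hydroxyl ends on the side of the C1–C3 bridge.

Step 14
Reactants: 21 1-(tert-butyldiphenylsilyloxy)-5-hydroxylongipina-3(15),7-dien-9-one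
Product: 24 O-[1-(tert-butyldiphenylsilyloxy)-9-oxolongipina-3(15),7-dien-5-yl] S-methyl dithiocarbonate, via sodium alkoxide 22 (not isolated), via sodium xanthate 23 (not isolated)
Conditions: NaH, imidazole (cat.), CS2 (excess, present from the start), THF, 0 °C; then MeI
Reagents that add atoms: carbon disulfide, S=C=S; iodomethane, CI
Why: Xanthate formation with CS2 present from the start, so that the alkoxide should be captured before retro-aldol cleavage and then S-methylated; the tertiary xanthate cannot undergo Chugaev elimination because its only β-hydrogens sit at bridgeheads.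

Step 15
Reactants: 24 O-[1-(tert-butyldiphenylsilyloxy)-9-oxolongipina-3(15),7-dien-5-yl] S-methyl dithiocarbonate
Product: 25 O-[1-(tert-butyldiphenylsilyloxy)-9-hydroxylongipina-3(15),7-dien-5-yl] S-methyl dithiocarbonate
Conditions: (S)-2-methyl-CBS-oxazaborolidine [(S)-1-methyl-3,3-diphenyltetrahydro-1H,3H-pyrrolo[1,2-c][1,3,2]oxazaborole] (cat.), catecholborane, toluene, −78 °C
Reagents that add atoms: none
Why: Corey–Bakshi–Shibata reduction gives reagent-controlled 1,2-delivery of hydride to the enone (the cage offers almost no facial bias at C9) and should set the C9 carbinol as in the target, while catecholborane spares the alkenes and the xanthate.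

Step 16
Reactants: 25 O-[1-(tert-butyldiphenylsilyloxy)-9-hydroxylongipina-3(15),7-dien-5-yl] S-methyl dithiocarbonate
Product: 26 1-(tert-butyldiphenylsilyloxy)longipina-3(15),7-dien-9-ol
Conditions: Bu3SnH, AIBN (cat.), PhSeSePh (cat.), benzene, 80 °C
Reagents that add atoms: none
Why: Barton–McCombie deoxygenation, in which the tertiary cyclobutyl radical can only take hydrogen on the outer face because C6 is held inside by the seven-membered ring (this sets C5); a 1,2-vinyl shift would contract the bridge to a more strained six-membered one and is further suppressed by the fast donor PhSeH formed in situ.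

Step 17
Reactants: 26 1-(tert-butyldiphenylsilyloxy)longipina-3(15),7-dien-9-ol
Product: 28 1-(tert-butyldiphenylsilyloxy)longipina-3(15),7-dien-9-yl (Z)-2-methylbut-2-enoate, via lithium alkoxide 27 (not isolated)
Conditions: LiN(SiMe3)2, THF, −78 °C; then the mixed anhydride made from angelic acid, 2,4,6-trichlorobenzoyl chloride and Et3N (toluene, rt), −78 to 0 °C
Reagents that add atoms: angelic acid, C/C=C(/C)C(=O)O
Why: Yamaguchi-type acylation of the hindered lithium alkoxide at low temperature should install the angelate without Z-to-E isomerisation; it is placed after step 16 because stannyl radicals would isomerise the angelate.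

Step 18
Reactants: 28 1-(tert-butyldiphenylsilyloxy)longipina-3(15),7-dien-9-yl (Z)-2-methylbut-2-enoate
Product: 29 1-hydroxylongipina-3(15),7-dien-9-yl (Z)-2-methylbut-2-enoate
Conditions: HF·pyridine, THF, rt
Reagents that add atoms: none
Why: Acidic fluoride cleaves the TBDPS ether without base, so the allylic angelate should survive unchanged.

Step 19
Reactants: 29 1-hydroxylongipina-3(15),7-dien-9-yl (Z)-2-methylbut-2-enoate
Product: 31 1-oxolongipina-2,7-dien-9-yl (Z)-2-methylbut-2-enoate, via non-conjugated ketone 30 (not isolated)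
Conditions: Dess–Martin periodinane, NaHCO3, CH2Cl2, rt; then Et3N, rt
Reagents that add atoms: none
Why: Dess–Martin oxidation removes the relay stereocentre, and mild base should move the methylidene double bond into conjugation through the C2 enolate, the only one possible because C11 is a bridgehead.

Step 20
Reactants: 31 1-oxolongipina-2,7-dien-9-yl (Z)-2-methylbut-2-enoate
Product: 32 7,8-dihydroxy-1-oxolongipin-2-en-9-yl (Z)-2-methylbut-2-enoate
Conditions: OsO4 (cat.), N-methylmorpholine N-oxide, acetone/H2O, rt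
Reagents that add atoms: osmium tetroxide, O=[Os](=O)(=O)=O (catalytic; its oxygen is replenished from N-methylmorpholine N-oxide, C[N+]1([O-])CCOCC1, and water, O)
Why: Catalytic syn-dihydroxylation should take place at the only electron-rich alkene (the enone and angelate double bonds are electron-poor) and anti to the allylic ester, giving O-8 trans to O-9 and O-7 cis to O-8.

Step 21
Reactants: 32 7,8-dihydroxy-1-oxolongipin-2-en-9-yl (Z)-2-methylbut-2-enoate
Product: 33 (4R,5S,7S,8S,9S,10R,11R)-7-hydroxy-8-(3-methylbutanoyloxy)-1-oxolongipin-2-en-9-yl (Z)-2-methylbut-2-enoate (CNP0251293.1)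
Conditions: isovaleric anhydride (1.05 equiv), DMAP (cat.), pyridine, CH2Cl2, −20 °C
Reagents that add atoms: isovaleric anhydride, CC(C)CC(=O)OC(=O)CC(C)C
Why: Kinetic acylation should select the C8 hydroxyl because the C7 hydroxyl is neopentyl (next to the CMe2 carbon), and low temperature limits acyl migration.

**Compound list**
1 | 1-(tert-butyldimethylsilyloxy)propan-2-one | CC(=O)CO[Si](C)(C)C(C)(C)C | starting material
2 | triethyl phosphonoacetate | CCOC(=O)CP(=O)(OCC)OCC | starting material
3 | ethyl (E)-4-(tert-butyldimethylsilyloxy)-3-methylbut-2-enoate | CCOC(=O)/C=C(\C)CO[Si](C)(C)C(C)(C)C | intermediate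
4 | (E)-4-(tert-butyldimethylsilyloxy)-3-methylbut-2-en-1-ol | OC/C=C(\C)CO[Si](C)(C)C(C)(C)C | intermediate
5 | (E)-4-(tert-butyldimethylsilyloxy)-3-methylbut-2-enal | O=C/C=C(\C)CO[Si](C)(C)C(C)(C)C | intermediate
6 | ethyl 3-methylbut-2-enoate | CCOC(=O)C=C(C)C | starting material
7 | lithium dienolate of 6 | CCOC([O-])=CC(C)=C.[Li+] | intermediate
8 | tert-butyl[(1-ethoxy-3-methylbuta-1,3-dien-1-yl)oxy]dimethylsilane | CCOC(=CC(C)=C)O[Si](C)(C)C(C)(C)C | intermediate
9 | ethyl (2E,5S,6E)-8-(tert-butyldimethylsilyloxy)-5-hydroxy-3,7-dimethylocta-2,6-dienoate | CCOC(=O)/C=C(\C)C[C@H](O)/C=C(\C)CO[Si](C)(C)C(C)(C)C | intermediate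
10 | ethyl (2E,5S,6E)-8-(tert-butyldimethylsilyloxy)-5-(tert-butyldiphenylsilyloxy)-3,7-dimethylocta-2,6-dienoate | CCOC(=O)/C=C(\C)C[C@H](O[Si](c1ccccc1)(c1ccccc1)C(C)(C)C)/C=C(\C)CO[Si](C)(C)C(C)(C)C | intermediate
11 | (2E,5S,6E)-8-(tert-butyldimethylsilyloxy)-5-(tert-butyldiphenylsilyloxy)-3,7-dimethylocta-2,6-dienoic acid | OC(=O)/C=C(\C)C[C@H](O[Si](c1ccccc1)(c1ccccc1)C(C)(C)C)/C=C(\C)CO[Si](C)(C)C(C)(C)C | intermediate
12 | acid chloride of 11 | ClC(=O)/C=C(\C)C[C@H](O[Si](c1ccccc1)(c1ccccc1)C(C)(C)C)/C=C(\C)CO[Si](C)(C)C(C)(C)C | intermediate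
13 | (5S,6E)-8-(tert-butyldimethylsilyloxy)-5-(tert-butyldiphenylsilyloxy)-7-methyl-3-methylideneocta-1,6-dien-1-one (vinylketene) | O=C=CC(=C)C[C@H](O[Si](c1ccccc1)(c1ccccc1)C(C)(C)C)/C=C(\C)CO[Si](C)(C)C(C)(C)C | intermediate
14 | (1R,4S,5R,7R)-4-(tert-butyldiphenylsilyloxy)-7-[(tert-butyldimethylsilyloxy)methyl]-7-methyl-2-methylidenebicyclo[3.1.1]heptan-6-one (7-methyl syn to the C2–C4 bridge; CH2OTBS and 4-OSi on the side of the carbonyl bridge) | O=C1[C@H]2[C@@H](O[Si](c3ccccc3)(c3ccccc3)C(C)(C)C)CC(=C)[C@@H]1[C@@]2(C)CO[Si](C)(C)C(C)(C)C | intermediate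
15 | (1R,4S,5R,7R)-4-(tert-butyldiphenylsilyloxy)-7-(hydroxymethyl)-7-methyl-2-methylidenebicyclo[3.1.1]heptan-6-one | O=C1[C@H]2[C@@H](O[Si](c3ccccc3)(c3ccccc3)C(C)(C)C)CC(=C)[C@@H]1[C@@]2(C)CO | intermediate
16 | (1R,4S,5R,7R)-4-(tert-butyldiphenylsilyloxy)-7-methyl-2-methylidene-6-oxobicyclo[3.1.1]heptane-7-carbaldehyde | O=C1[C@H]2[C@@H](O[Si](c3ccccc3)(c3ccccc3)C(C)(C)C)CC(=C)[C@@H]1[C@@]2(C)C=O | intermediate
17 | 3-methylbut-1-yne | C#CC(C)C | starting material
18 | (1R,4S,5R,7R)-4-(tert-butyldiphenylsilyloxy)-7-[(E)-1-hydroxy-4-methylpent-2-enyl]-7-methyl-2-methylidenebicyclo[3.1.1]heptan-6-one (mixture of carbinol epimers) | O=C1[C@H]2[C@@H](O[Si](c3ccccc3)(c3ccccc3)C(C)(C)C)CC(=C)[C@@H]1[C@@]2(C)C(O)/C=C/C(C)C | intermediate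
19 | (1R,4S,5R,7R)-4-(tert-butyldiphenylsilyloxy)-7-methyl-7-[(E)-4-methylpent-2-enoyl]-2-methylidenebicyclo[3.1.1]heptan-6-one | O=C1[C@H]2[C@@H](O[Si](c3ccccc3)(c3ccccc3)C(C)(C)C)CC(=C)[C@@H]1[C@@]2(C)C(=O)/C=C/C(C)C | intermediate
20 | potassium dienolate of 19 | O=C1[C@H]2[C@@H](O[Si](c3ccccc3)(c3ccccc3)C(C)(C)C)CC(=C)[C@@H]1[C@@]2(C)C([O-])=CC=C(C)C.[K+] | intermediate
21 | 1-(tert-butyldiphenylsilyloxy)-5-hydroxylongipina-3(15),7-dien-9-one (5-OH on the side of the C1–C3 bridge) | O=C1C=CC(C)(C)[C@]2(O)[C@H]3[C@@H](O[Si](c4ccccc4)(c4ccccc4)C(C)(C)C)CC(=C)[C@@H]2[C@@]13C | intermediate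
22 | sodium alkoxide of 21 | O=C1C=CC(C)(C)[C@]2([O-])[C@H]3[C@@H](O[Si](c4ccccc4)(c4ccccc4)C(C)(C)C)CC(=C)[C@@H]2[C@@]13C.[Na+] | intermediate
23 | sodium O-alkyl dithiocarbonate of 21 | O=C1C=CC(C)(C)[C@]2(OC(=S)[S-])[C@H]3[C@@H](O[Si](c4ccccc4)(c4ccccc4)C(C)(C)C)CC(=C)[C@@H]2[C@@]13C.[Na+] | intermediate
24 | O-[1-(tert-butyldiphenylsilyloxy)-9-oxolongipina-3(15),7-dien-5-yl] S-methyl dithiocarbonate | O=C1C=CC(C)(C)[C@]2(OC(=S)SC)[C@H]3[C@@H](O[Si](c4ccccc4)(c4ccccc4)C(C)(C)C)CC(=C)[C@@H]2[C@@]13C | intermediate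
25 | O-[1-(tert-butyldiphenylsilyloxy)-9-hydroxylongipina-3(15),7-dien-5-yl] S-methyl dithiocarbonate | O[C@@H]1C=CC(C)(C)[C@]2(OC(=S)SC)[C@H]3[C@@H](O[Si](c4ccccc4)(c4ccccc4)C(C)(C)C)CC(=C)[C@@H]2[C@@]13C | intermediate
26 | 1-(tert-butyldiphenylsilyloxy)longipina-3(15),7-dien-9-ol | O[C@@H]1C=CC(C)(C)[C@@H]2[C@H]3[C@@H](O[Si](c4ccccc4)(c4ccccc4)C(C)(C)C)CC(=C)[C@@H]2[C@@]13C | intermediate
27 | lithium alkoxide of 26 | [Li+].[O-][C@@H]1C=CC(C)(C)[C@@H]2[C@H]3[C@@H](O[Si](c4ccccc4)(c4ccccc4)C(C)(C)C)CC(=C)[C@@H]2[C@@]13C | intermediate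
28 | 1-(tert-butyldiphenylsilyloxy)longipina-3(15),7-dien-9-yl (Z)-2-methylbut-2-enoate | C/C=C(/C)C(=O)O[C@@H]1C=CC(C)(C)[C@@H]2[C@H]3[C@@H](O[Si](c4ccccc4)(c4ccccc4)C(C)(C)C)CC(=C)[C@@H]2[C@@]13C | intermediate
29 | 1-hydroxylongipina-3(15),7-dien-9-yl (Z)-2-methylbut-2-enoate | C/C=C(/C)C(=O)O[C@@H]1C=CC(C)(C)[C@@H]2[C@H]3[C@@H](O)CC(=C)[C@@H]2[C@@]13C | intermediate
30 | 1-oxolongipina-3(15),7-dien-9-yl (Z)-2-methylbut-2-enoate | C/C=C(/C)C(=O)O[C@@H]1C=CC(C)(C)[C@@H]2[C@H]3C(=O)CC(=C)[C@@H]2[C@@]13C | intermediate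
31 | 1-oxolongipina-2,7-dien-9-yl (Z)-2-methylbut-2-enoate | C/C=C(/C)C(=O)O[C@@H]1C=CC(C)(C)[C@@H]2[C@H]3C(=O)C=C(C)[C@@H]2[C@@]13C | intermediate
32 | 7,8-dihydroxy-1-oxolongipin-2-en-9-yl (Z)-2-methylbut-2-enoate (O-8 trans to O-9, O-7 cis to O-8) | C/C=C(/C)C(=O)O[C@@H]1[C@@H](O)[C@@H](O)C(C)(C)[C@@H]2[C@H]3C(=O)C=C(C)[C@@H]2[C@@]13C | intermediate
33 | (4R,5S,7S,8S,9S,10R,11R)-7-hydroxy-8-(3-methylbutanoyloxy)-1-oxolongipin-2-en-9-yl (Z)-2-methylbut-2-enoate | C/C=C(/C)C(=O)O[C@@H]1[C@@H](OC(=O)CC(C)C)[C@@H](O)C(C)(C)[C@@H]2[C@H]3C(=O)C=C(C)[C@@H]2[C@@]13C | target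

Total step count: 21. Longest linear sequence: 20 steps (steps 1–3 and 5–21; step 4 prepares the dienol ether).

**Steps most likely to fail**

Step 13. The aldol equilibrium may lie on the side of the open enone (retro-aldol), or γ-deprotonation may be too slow to compete with decomposition. The fallback sets out from 19: LiN(SiMe3)2 in THF at −78 °C followed by N-bromosuccinimide should give the α-bromo-β,γ-unsaturated ketone F1 (its allylic isomer, the γ-bromo enone, would serve equally). Activated Zn in THF then forms a carbon-bound allylzinc species, so dienolate geometry no longer matters. Its γ-addition to the cyclobutanone (vinylogous Reformatsky reaction) gives a covalent zinc aldolate that should not revert, and aqueous NH4Cl gives 21, where the route is rejoined.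

Step 14. The tertiary alkoxide may fragment by retro-aldol cleavage before capture, or may be too congested to add to CS2. The fallback sets out from 21 and avoids the alkoxide: oxalyl chloride without base, then methanol and pyridine, should give the tertiary methyl oxalate F2. Reduction under the conditions of step 15 gives the allylic alcohol F3, and Bu3SnH with AIBN in toluene at 110 °C (radical deoxygenation of a tertiary oxalate) gives 26, where the route is rejoined.

Step 16. The C5 radical may attack the C7=C8 double bond (3-exo closure) and cause a 1,2-vinyl shift that contracts the four-carbon bridge. The fallback sets out from 25 and masks the alkene: hydroxyl-directed epoxidation with VO(acac)2 and t-BuOOH, selective for the allylic-alcohol alkene over the methylidene, should give the epoxy alcohol F4. Barton–McCombie reduction as in step 16 then gives the deoxygenated epoxy alcohol F5 with no π bond next to the radical. NaI, NaOAc and AcOH, then Zn (iodohydrin formation and reductive elimination) restore the alkene and give 26, where the route is rejoined.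

**Further compounds**
F1 | step 13 | (1R,4S,5R,7R)-7-(2-bromo-4-methylpent-3-enoyl)-4-(tert-butyldiphenylsilyloxy)-7-methyl-2-methylidenebicyclo[3.1.1]heptan-6-one (bromide epimers) | O=C1[C@H]2[C@@H](O[Si](c3ccccc3)(c3ccccc3)C(C)(C)C)CC(=C)[C@@H]1[C@@]2(C)C(=O)C(Br)C=C(C)C
F2 | step 14 | 1-(tert-butyldiphenylsilyloxy)-9-oxolongipina-3(15),7-dien-5-yl methyl oxalate | O=C1C=CC(C)(C)[C@]2(OC(=O)C(=O)OC)[C@H]3[C@@H](O[Si](c4ccccc4)(c4ccccc4)C(C)(C)C)CC(=C)[C@@H]2[C@@]13C
F3 | step 14 | 1-(tert-butyldiphenylsilyloxy)-9-hydroxylongipina-3(15),7-dien-5-yl methyl oxalate | O[C@@H]1C=CC(C)(C)[C@]2(OC(=O)C(=O)OC)[C@H]3[C@@H](O[Si](c4ccccc4)(c4ccccc4)C(C)(C)C)CC(=C)[C@@H]2[C@@]13C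
F4 | step 16 | O-[1-(tert-butyldiphenylsilyloxy)-7,8-epoxy-9-hydroxylongipin-3(15)-en-5-yl] S-methyl dithiocarbonate (epoxide syn to the 9-hydroxyl) | O[C@@H]1[C@@H]5O[C@@H]5C(C)(C)[C@]2(OC(=S)SC)[C@H]3[C@@H](O[Si](c4ccccc4)(c4ccccc4)C(C)(C)C)CC(=C)[C@@H]2[C@@]13C
F5 | step 16 | 1-(tert-butyldiphenylsilyloxy)-7,8-epoxylongipin-3(15)-en-9-ol | O[C@@H]1[C@@H]5O[C@@H]5C(C)(C)[C@@H]2[C@H]3[C@@H](O[Si](c4ccccc4)(c4ccccc4)C(C)(C)C)CC(=C)[C@@H]2[C@@]13C
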